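Count turnovers first: delta and theta repeat the west and south-west runs except for their charge of protic impurity.

| flask | starting material | gas phase | protic impurity | remark | time |
|---|---|---|---|---|---|
| west | 10 mM | 1.7 mM (held) | 2.5 mM | run made earlier |  |
| south-west | 10 mM | 1.7 mM (held) | 4 mM | run made earlier |  |
| delta | 10 mM | 1.7 mM (held) | 2.00 mM |  | 30 h |
| theta | 10 mM | 1.7 mM (held) | 3.00 mM |  | 30 h |

- west (time / h: target / %, starting material / %, side product / %): 4.00: 4.1, 55.3, 15.2; 10.0: 6.6, 34.8, 30.0; 20.0: 10.3, 17.9, 45.8; 30.0: 13.7, 7.5, 54.6
- south-west (time / h: target / %, starting material / %, side product / %): 4.00: 3.4, 45.3, 13.1; 10.0: 5.2, 29.6, 26.2; 20.0: 9.5, 12.2, 36.8; 30.0: 11.5, 6.2, 43.8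

(scatter of a reading: 1 percentage point)

- amounts and yields of target count crystals too
- given per volume of solution although it is solid: crystals
- at the start none of the gas is dissolved
- the analysis behind the earlier runs scatters by 1 percentage point, standard deviation
- steps that have been proposed: gas phase <-> dissolved gas; starting material + dissolved gas -> target; starting material -> side product; crystals <-> target; starting material + protic impurity -> quenched substrate; dissolved gas -> decomposed reagent

- which of these there is most of at the end, counted by the starting material in it, delta (target / side product / starting material)
- which of these there is most of at the end, counted by the starting material in it, theta (target / side product / starting material)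
- final amount of the leader among these, as a percentage of the starting material charged, in delta
- final amount of the leader among these, as a percentage of the starting material charged, in theta

Between 4.00 h and 30.0 h the starting material in the west run falls from 55.3% to 7.5%, a rate constant of 0.0768 h⁻¹, and the south-west run reads 0.0765 h⁻¹, the same pace, a pseudo-first-order decay. Its inverse is the turnover time 13.0 h, the time in which the starting material falls to 36.8% of its value, so 30 h in delta or theta is 2.31 turnovers and leaves 9.97% of what takes part.

But that decay, applied to the whole charge, puts the west run at 73.5% after 4.00 h, and the reading is 55.3%. The sum of target, starting material and side product explains the gap: at 4.00 h it is 74.6% in west and 61.8% in south-west, and at 30.0 h it is 75.8% and 61.5%. The missing parts lie near [protic impurity]/[starting material], 25.0% and 40.0%, and they are already missing at a first reading earlier than one turnover. The usable share is therefore 80.0% in delta and 70.0% in theta.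

A further doubt is the split of what decays, yet side product takes 79.9% of the two products in west and 79.2% in south-west. This reckoning therefore gives side product 57.6% in delta, ahead of target and starting material, and 50.4% in theta.

The forecast names side product at 58.3% (56% to 60.5%) for delta and side product at 51% (49% to 53%) for theta, both higher than the reckoning here; it counts the same usable shares but reads that “Side product at 30 h is 0.73 of the usable amount”, where the reckoning here has 0.719 of it.

The simulation gives side product at 56.9% in delta and side product at 49.8% in theta, both inside the forecast's ranges. The steps and their constants are these:

    gas phase ⇌ dissolved gas, rate k1*(csat - [dissolved gas]) (kL = 0.470 h⁻¹)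
    starting material + dissolved gas → target (k = 60.0 M⁻¹ h⁻¹)
    starting material → side product (k = 0.0580 h⁻¹)
    crystals ⇌ target, rate k4*(cs4 - [target]) while solid is left; crystals form when [target] > cs4 (solubility = 0.180 mM, k = 28.0 h⁻¹)
    starting material + protic impurity → quenched substrate (k = 350 M⁻¹ h⁻¹)
    dissolved gas → decomposed reagent (k = 2.50 h⁻¹)

Theta read at 8.0 h has had 0.615 turnovers, since that time is shorter than the turnover time, and the same reckoning puts starting material at 37.9% and side product at 25.7%, so starting material leads there. That neighbouring flask holds 38.9% starting material and 25.1% side product.

All runs come from a simulation with made-up constants, and the scatter is random.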